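**Retrosynthetic overview**
1. Target 14 ⇒ C5–aryl bond: (R)-ester 10 + bromohydroquinone 12, joined last by one-pot C–H borylation/Suzuki coupling.
2. Ester C–O bond at the stereocentre ⇒ racemic carbinol 5 + isovaleryl carbonate 8. This enantioconvergent acylation is the key step: it makes the ester and sets (R) in one operation.
3. Carbinol 5 ⇒ furan-3-carbaldehyde 1 + prenyl chloride 2 (α-selective barium allylation).
4. No ring is formed: the furan and benzene rings are bought.

Assumption: the stereocentre in the given SMILES is (R) (O > furan-3-yl > CH2 > H), and (R)-BTM is taken to acylate the (R)-carbinol as it does aryl alkyl carbinols; this sense is recalled, not verified, so if the first run shows the opposite, (S)-BTM is used.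

Step 1
Reactants: 1 furan-3-carbaldehyde; 2 1-chloro-3-methylbut-2-ene (prenyl chloride); 3 barium iodide (anhydrous)
Product: 5 rac-1-(furan-3-yl)-4-methylpent-3-en-1-ol, via prenylbarium chloride 4 (not isolated)
Conditions: 3, Li biphenylide (2 equiv), THF, rt (active Ba); 2, −78 °C, 30 min; then 1, −78 °C; 1 M HCl quench
Reagents that add atoms: none
Why: Organobarium carbonyl allylation (Barbier-type): allylic barium reagents made at −78 °C add to aldehydes at the α-carbon, unlike Mg, Zn or In prenyl reagents, so the linear homoprenyl carbinol forms; the product is racemic and the stereocentre is fixed in step 3.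

Step 2
Reactants: 6 3-methylbutanoic acid (isovaleric acid); 7 isopropyl chloroformate
Product: 8 3-methylbutanoic isopropyl carbonic anhydride
Conditions: Et3N (1.0 equiv), Et2O, −10 to 0 °C, 1 h; filter under Ar, concentrate cold, use fresh
Reagents that add atoms: none
Why: Classical mixed carboxylic–carbonic anhydride formation; the triethylammonium carboxylate displaces chloride from the chloroformate, and low temperature suppresses disproportionation.

Step 3
Reactants: 5 rac-1-(furan-3-yl)-4-methylpent-3-en-1-ol; 8 3-methylbutanoic isopropyl carbonic anhydride (1.4 equiv)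
Product: 10 (R)-1-(furan-3-yl)-4-methylpent-3-en-1-yl 3-methylbutanoate, via furyl ketone 9 (not isolated)
Conditions: (R)-BTM (5 mol%), (η5-C5Ph5)Ru(CO)2Cl (5 mol%), KOtBu (5 mol%), toluene/t-AmOH 1:1, 10 °C, 48 h, Ar
Reagents that add atoms: none
Why: Proposed new method: a non-enzymatic acylative dynamic kinetic resolution that pairs a chiral isothiourea with a Ru racemisation catalyst and delivers an isovaleryl group from an acyl carbonate. The Ru alkoxide of either enantiomer of 5 undergoes reversible β-hydride elimination through the Ru-bound ketone 9, so the slow (S)-carbinol is racemised continuously. (R)-BTM attacks the carboxylic C=O of 8 to give an N-isovaleryl isothiouronium ion; the furan ring of the (R)-carbinol stacks on the cationic benzothiazolium face (cation–π) with the homoprenyl chain turned away from the catalyst's phenyl group, and the isopropyl carbonate counter-ion acts as the base and then leaves as CO2 and isopropanol, so no carboxylic acid forms to poison the Ru centre. The ester 10 is not a substrate for Ru, which locks (R). Closest known reactions: isothiourea-catalysed kinetic resolution of aryl alkyl carbinols with anhydrides, and Ru/chiral-DMAP or Ru/lipase dynamic kinetic resolutions of secondary alcohols.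

Step 4
Reactants: 10 (R)-1-(furan-3-yl)-4-methylpent-3-en-1-yl 3-methylbutanoate; 11 bis(pinacolato)diboron (1.0 equiv); 12 2-bromobenzene-1,4-diol (bromohydroquinone, 1.2 equiv)
Product: 14 (R)-1-[5-(2,5-dihydroxyphenyl)furan-3-yl]-4-methylpent-3-en-1-yl 3-methylbutanoate, via furyl pinacol boronate 13 (not isolated)
Conditions: [Ir(OMe)(cod)]2 (1.5 mol%), dtbpy (3 mol%), THF, rt; evaporate volatiles; then 12, XPhos Pd G3 (2 mol%), degassed 0.5 M aq K3PO4 (4 equiv), THF, 40 °C, Ar; work-up with aq Na2S2O4
Reagents that add atoms: none
Why: Ir-catalysed C–H borylation is sterically controlled and goes to the furan α-position remote from the branched 3-substituent (C5); Suzuki–Miyaura coupling with a fast precatalyst at 40 °C outruns protodeboronation, tolerates the free phenols and the ester, and leaves the stereocentre untouched.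

**Compound list**
1 | furan-3-carbaldehyde | O=Cc1ccoc1 | starting material
2 | 1-chloro-3-methylbut-2-ene (prenyl chloride) | CC(C)=CCCl | starting material
3 | barium iodide (anhydrous) | [Ba+2].[I-].[I-] | starting material
4 | (3-methylbut-2-en-1-yl)barium chloride | CC(C)=CC[Ba]Cl | intermediate
5 | rac-1-(furan-3-yl)-4-methylpent-3-en-1-ol | CC(C)=CCC(O)c1ccoc1 | intermediate
6 | 3-methylbutanoic acid | CC(C)CC(=O)O | starting material
7 | isopropyl chloroformate | CC(C)OC(=O)Cl | starting material
8 | 3-methylbutanoic isopropyl carbonic anhydride | CC(C)CC(=O)OC(=O)OC(C)C | intermediate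
9 | 1-(furan-3-yl)-4-methylpent-3-en-1-one (transient, Ru-bound, in the racemisation cycle) | CC(C)=CCC(=O)c1ccoc1 | intermediate
10 | (R)-1-(furan-3-yl)-4-methylpent-3-en-1-yl 3-methylbutanoate | CC(C)=CC[C@@H](OC(=O)CC(C)C)c1ccoc1 | intermediate
11 | bis(pinacolato)diboron | CC1(C)OB(B2OC(C)(C)C(C)(C)O2)OC1(C)C | starting material
12 | 2-bromobenzene-1,4-diol | Oc1ccc(O)c(Br)c1 | starting material
13 | (R)-4-methyl-1-[5-(4,4,5,5-tetramethyl-1,3,2-dioxaborolan-2-yl)furan-3-yl]pent-3-en-1-yl 3-methylbutanoate | CC(C)=CC[C@@H](OC(=O)CC(C)C)c1coc(B2OC(C)(C)C(C)(C)O2)c1 | intermediate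
14 | (R)-1-[5-(2,5-dihydroxyphenyl)furan-3-yl]-4-methylpent-3-en-1-yl 3-methylbutanoate | CC(C)=CC[C@@H](OC(=O)CC(C)C)c1coc(-c2cc(O)ccc2O)c1 | target

**Step count**
Total steps: 4. Longest linear sequence: 3 (steps 1, 3, 4); step 2 is the one-step preparation of the acyl donor.

**Steps most likely to fail**

Step 3 (the proposed new step). The selectivity factor of BTM for a small 3-furyl π-system may be modest, the isothiourea may slow the Ru catalyst, and some carbonate transfer from 8 is possible. The ee of 10 is checked by chiral HPLC. The fallback uses known chemistry and sets out from 5: Dess–Martin periodinane (NaHCO3, CH2Cl2, 0 °C) gives the ketone 9, here isolated. Reduction with (S)-Me-CBS (15 mol%) and catecholborane in toluene at −78 °C gives (R)-1-(furan-3-yl)-4-methylpent-3-en-1-ol F2, the furyl group acting as the large substituent. Acylation with isovaleryl chloride, pyridine and catalytic DMAP in CH2Cl2 at 0 °C proceeds with retention and comes back to the route at 10.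

Step 1. Active barium is demanding to prepare, and any warming erodes the α:γ ratio; the γ-adduct and biphenyl must be removed by chromatography. The fallback sets out from 1: allylmagnesium bromide in THF at 0 °C gives rac-1-(furan-3-yl)but-3-en-1-ol F1. Cross-metathesis of this with 2-methylbut-2-ene as co-solvent (Grubbs second-generation catalyst, 3 mol%, CH2Cl2, 40 °C) turns the terminal alkene into the prenyl group and comes back to the route at 5.

Step 4. The free hydroquinone can be oxidised to the quinone or slow the oxidative addition, and the 2-furyl boronate 13 can protodeboronate. The fallback sets out from 10 (borylated to 13 as before) and from 12: silylation of 12 (TBSCl, imidazole, DMF, rt) gives 2-bromo-1,4-bis(tert-butyldimethylsilyloxy)benzene F3. Suzuki coupling of 13 with this bromide under the same Pd conditions gives (R)-1-{5-[2,5-bis(tert-butyldimethylsilyloxy)phenyl]furan-3-yl}-4-methylpent-3-en-1-yl 3-methylbutanoate F4. KHF2 in MeOH at rt then cleaves only the aryl silyl ethers and comes back to the route at 14.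

**Further compounds**
F1 | step 1 | rac-1-(furan-3-yl)but-3-en-1-ol | C=CCC(O)c1ccoc1
F2 | step 3 | (R)-1-(furan-3-yl)-4-methylpent-3-en-1-ol | CC(C)=CC[C@@H](O)c1ccoc1
F3 | step 4 | 2-bromo-1,4-bis(tert-butyldimethylsilyloxy)benzene | CC(C)(C)[Si](C)(C)Oc1ccc(O[Si](C)(C)C(C)(C)C)c(Br)c1
F4 | step 4 | (R)-1-{5-[2,5-bis(tert-butyldimethylsilyloxy)phenyl]furan-3-yl}-4-methylpent-3-en-1-yl 3-methylbutanoate | CC(C)=CC[C@@H](OC(=O)CC(C)C)c1coc(-c2cc(O[Si](C)(C)C(C)(C)C)ccc2O[Si](C)(C)C(C)(C)C)c1
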